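**Retrosynthetic overview**

- Numbering (hexahydronaphthalene): ring A = C4a–C5–C6–C7=C8–C8a, ring B = C8a–C1–C2=C3–C4–C4a. The strategy rests on C8a, the quaternary ring-fusion carbon that is the α-carbon of the angular CO2H and is bonded to the sp2 carbon C8 of the cis C7=C8 bond of ring A: the product pattern of an enolate vinylation.
- Key disconnection C8a–C8: zerovalent palladium couples the C8a ester enolate of ring B with a (Z)-bromoalkene tethered on C4a (22 → 24). Ring A is closed last.
- C5–C6 comes from iodide 16 and the SAMP hydrazone of (S)-citronellal, which sets C6. The C7 aldehyde then becomes (Z)-CH=CHBr by a Wittig reaction.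
- Ring B is made first: endo Diels–Alder reaction of triene 10 with (5R)-5-(l-menthyloxy)furan-2(5H)-one sets C1 and C4a in the absolute sense, and the acetal carbon is reduced to C5. The triene comes from alkyne methylalumination and a Suzuki coupling.
- End game: desilylation, oxidation of the arm CH2OH, and SN2 demethylation of the angular ester.

Key step: step 15

Remark: dienophile 11 is taken as a catalogue compound (otherwise two steps from furfural and (−)-menthol). The C8a configuration drawn for 12–22 is that of the endo adduct and is erased on enolisation in step 15. "Arm" means the (E)-2-(trans-4-substituted cyclohexyl)prop-1-enyl group on C1.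

**Route**

Step 1
Reactants: 1 trans-4-(methoxycarbonyl)cyclohexane-1-carboxylic acid
Product: 2 methyl trans-4-(hydroxymethyl)cyclohexane-1-carboxylate
Conditions: BH3·SMe2, THF, 0 °C → rt
Reagents that add atoms: none
Why: chemoselective borane reduction of a carboxylic acid through its acyloxyborane leaves the methyl ester and the trans ring untouched.

Step 2
Reactants: 2 methyl trans-4-(hydroxymethyl)cyclohexane-1-carboxylate
Product: 3 methyl trans-4-{[(tert-butyldimethylsilyl)oxy]methyl}cyclohexane-1-carboxylate
Conditions: TBSCl, imidazole, DMF, rt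
Reagents that add atoms: tert-butyldimethylsilyl chloride, CC(C)(C)[Si](C)(C)Cl
Why: standard silylation of a primary alcohol gives an ether that should last through the organometallic, basic and mildly acidic steps up to step 16.

Step 3
Reactants: 3 methyl trans-4-{[(tert-butyldimethylsilyl)oxy]methyl}cyclohexane-1-carboxylate
Product: 4 trans-4-{[(tert-butyldimethylsilyl)oxy]methyl}cyclohexane-1-carbaldehyde
Conditions: i-Bu2AlH (1.1 equiv), CH2Cl2, −78 °C; MeOH, aq. potassium sodium tartrate
Reagents that add atoms: none
Why: partial hydride reduction of an ester stops at the aldehyde because the tetrahedral aluminium hemiacetal is stable at −78 °C and collapses only on work-up.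

Step 4
Reactants: 4 trans-4-{[(tert-butyldimethylsilyl)oxy]methyl}cyclohexane-1-carbaldehyde
Product: 5 tert-butyl[(trans-4-ethynylcyclohexyl)methoxy]dimethylsilane
Conditions: TMSCHN2, n-BuLi, THF, −78 °C → rt
Reagents that add atoms: (trimethylsilyl)diazomethane, C[Si](C)(C)C=[N+]=[N-]
Why: Colvin homologation (addition of lithiated TMS-diazomethane, Peterson-type loss of silanolate, 1,2-hydride shift of the alkylidene carbene) gives the terminal alkyne at low temperature, so the epimerisable α-carbon should keep the trans arrangement.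

Step 5
Reactants: 5 tert-butyl[(trans-4-ethynylcyclohexyl)methoxy]dimethylsilane
Product: 7 tert-butyl({trans-4-[(E)-1-iodoprop-1-en-2-yl]cyclohexyl}methoxy)dimethylsilane, via alkenyl(dimethyl)alane 6 (not isolated)
Conditions: Me3Al (2.5 equiv), Cp2ZrCl2 (0.25 equiv), CH2Cl2, 0 °C → rt; then I2, THF, −30 → 0 °C
Reagents that add atoms: trimethylaluminium, C[Al](C)C; iodine, II
Why: Negishi zirconium-catalysed methylalumination adds CH3 and Al syn across the alkyne with Al on the terminal carbon, and iodine replaces aluminium with retention, which fixes the E geometry of the arm alkene.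

Step 6
Reactants: 8 2-methylbut-1-en-3-yne
Product: 9 (E)-4,4,5,5-tetramethyl-2-(3-methylbuta-1,3-dien-1-yl)-1,3,2-dioxaborolane
Conditions: pinacolborane, Cp2Zr(H)Cl (5 mol%), Et3N (10 mol%), neat, 60 °C
Reagents that add atoms: pinacolborane, CC1(C)OBOC1(C)C
Why: zirconium-catalysed syn hydroboration of the terminal alkyne places boron on the terminal carbon and gives the E dienylboronate, leaving the 1,1-disubstituted alkene untouched.

Step 7
Reactants: 7 tert-butyl({trans-4-[(E)-1-iodoprop-1-en-2-yl]cyclohexyl}methoxy)dimethylsilane; 9 (E)-4,4,5,5-tetramethyl-2-(3-methylbuta-1,3-dien-1-yl)-1,3,2-dioxaborolane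
Product: 10 tert-butyldimethyl({trans-4-[(2E,4E)-6-methylhepta-2,4,6-trien-2-yl]cyclohexyl}methoxy)silane
Conditions: Pd(PPh3)4 (5 mol%), aq. KOH, THF, 50 °C, dark, 2,6-di-tert-butyl-4-methylphenol (BHT, trace)
Reagents that add atoms: none
Why: Suzuki–Miyaura coupling of an alkenyl iodide with an alkenylboronate proceeds with retention at both sp2 carbons and should give the (E,E)-triene.

Step 8
Reactants: 10 tert-butyldimethyl({trans-4-[(2E,4E)-6-methylhepta-2,4,6-trien-2-yl]cyclohexyl}methoxy)silane; 11 (5R)-5-[(1R,2S,5R)-menthyloxy]furan-2(5H)-one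
Product: 12 endo adduct: ring B (C2=C3 with CH3 on C3) cis-fused to a γ-menthyloxy lactone, with the lactone C=O on C8a, the acetal carbon (future C5) on C4a and the arm on C1 all cis, and the menthyloxy group anti to ring B
Conditions: toluene, 115 °C (sealed tube), BHT (trace), 48 h
Reagents that add atoms: none
Why: Diels–Alder reaction of the only diene unit that can reach s-cis (C4H2=C3(CH3)–C2H=C1H), in which the 1-alkenyl and 3-methyl groups both direct C1 to the α-carbon of the butenolide, the endo transition state puts arm, carbonyl and acetal carbon cis (C1 and C4a set relative to each other), and addition anti to the menthyloxy group sets their absolute configuration.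

Step 9
Reactants: 12 endo menthyloxy lactone adduct
Product: 15 methyl ester of ring B with C5H2OH on C4a (CO2Me on C8a and the arm on C1 cis to it), via potassium formyl carboxylate 13 (not isolated), via potassium hydroxy carboxylate 14 (not isolated)
Conditions: KOH (1.1 equiv), NaBH4 (1.0 equiv), EtOH–H2O, 0 °C → rt; acetone; solid CO2 to pH 8–9; evaporate; MeI (3 equiv), DMF, 0 °C → rt
Reagents that add atoms: potassium hydroxide, [K+].[OH-]; iodomethane, CI
Why: saponification of the acyl acetal releases menthol and the C5 aldehyde, which the borohydride already present should reduce faster than C4a can enolise, and because the mixture is never taken below pH 8 the cis hydroxy carboxylate cannot lactonise and is trapped by SN2 O-methylation in DMF (reductive removal of the auxiliary from a 5-alkoxyfuranone adduct followed by carboxylate alkylation), with menthol removed at the chromatography of 15.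

Step 10
Reactants: 15 hydroxy methyl ester of ring B
Product: 16 methyl ester of ring B with C5H2I on C4a
Conditions: I2, PPh3, imidazole, CH2Cl2, 0 °C, dark
Reagents that add atoms: iodine, II
Why: Appel-type iodination (Garegg–Samuelsson conditions) converts the primary alcohol of freshly made 15 through its alkoxyphosphonium salt under neutral conditions, which should outrun relactonisation, and the stereocentres are not involved.

Step 11
Reactants: 17 (S)-citronellal
Product: 18 (E)-SAMP hydrazone of (S)-citronellal
Conditions: SAMP (1.05 equiv), CH2Cl2, MgSO4, 0 °C → rt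
Reagents that add atoms: SAMP, (S)-1-amino-2-(methoxymethyl)pyrrolidine, COC[C@@H]1CCCN1N
Why: condensation of an aldehyde with a 1,1-disubstituted hydrazine gives the E hydrazone and installs the auxiliary for step 12.

Step 12
Reactants: 18 (E)-SAMP hydrazone of (S)-citronellal; 16 methyl ester of ring B with C5H2I on C4a
Product: 20 SAMP hydrazone alkylated at C6 (C5–C6 bond formed), via lithium azaenolate 19 (not isolated)
Conditions: 18 (1.5 equiv), LiN(i-Pr)2 (1.45 equiv), THF, 0 °C; −100 °C, add 16; → −20 °C, 14 h
Reagents that add atoms: none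
Why: Enders SAMP-hydrazone alkylation, in which the chelated azaenolate (E at C=C, Z at C–N) is attacked by the primary iodide on the face left open by the methoxymethylpyrrolidine and so sets C6 with the topicity that turns pentan-3-one and propyl iodide into (S)-4-methylheptan-3-one; keeping the amide base below the hydrazone leaves none for the ester.

Step 13
Reactants: 20 SAMP hydrazone alkylated at C6
Product: 21 C7 aldehyde (ring B methyl ester carrying CH2–CH(CHO)–[(S)-6-methylhept-5-en-2-yl] on C4a)
Conditions: sat. aq. oxalic acid, Et2O, rt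
Reagents that add atoms: water, O
Why: two-phase hydrolysis of the hydrazone with oxalic acid is mild enough to spare the α-stereocentre C6 and the silyl ether, and returns the auxiliary as its oxalate.

Step 14
Reactants: 21 C7 aldehyde
Product: 22 ring B methyl ester with enolisable C8a–H and the (Z)-2-bromovinyl group on C6
Conditions: Ph3P(CH2Br)Br, KOt-Bu, THF, −78 °C; then 21, −78 → −30 °C
Reagents that add atoms: (bromomethyl)triphenylphosphonium bromide, BrC[P+](c1ccccc1)(c1ccccc1)c1ccccc1.[Br-]
Why: Wittig reaction of the unstabilised bromomethylene ylide at low temperature is under kinetic control and should give mainly the (Z)-bromoalkene, with the ylide pre-formed so that no free base reaches C6.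

Step 15
Reactants: 22 ring B methyl ester with the (Z)-bromovinyl chain
Product: 24 cis-fused hexahydronaphthalene methyl ester with the silyl-protected arm, via potassium ester enolate 23 (not isolated)
Conditions: KN(SiMe3)2 (1.1 equiv), THF, −78 °C, 30 min; Pd2(dba)3 (5 mol%), P(t-Bu)3 (12 mol%), toluene, −78 °C → rt
Reagents that add atoms: none
Why: KN(SiMe3)2 removes the only α-hydrogen (C8a–H) at −78 °C before the catalyst is added, so no free base is left to take HBr from the (Z)-bromoalkene; zerovalent palladium carrying one P(t-Bu)3 then inserts into the C8–Br bond with retention, the enolate displaces bromide on palladium, and C–C reductive elimination from the carbon-bound enolate forms C8a–C8 (intramolecular Buchwald–Hartwig-type α-alkenylation of an ester enolate, the alkenyl counterpart of ester α-arylation). Ring A closes through a seven-membered palladacycle as a six-membered ring with the former bromoalkene endocyclic (6-(enolexo)-endo-trig), and the Z geometry becomes the cis C7=C8 bond. The new quaternary centre C8a is controlled by the C4a stereocentre: allylic 1,3-strain with the tetrasubstituted enolate turns the C4a–C5 bond axial, and from there the four-atom tether with its cis double bond reaches only the face of C8a syn to C5, which gives the cis ring fusion and leaves CO2Me trans to the arm. The step needs cis over trans fusion and coupling over reduction; the short rigid tether should secure the first, and the bulky electron-rich phosphine, which speeds reductive elimination past β-hydride loss from C1–H or C4a–H, the second. Either face of C8a puts one sp2 substituent next to the arm on C1, so the arm should cost rate more than selectivity.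

Step 16
Reactants: 24 cis-fused hexahydronaphthalene methyl ester with the silyl-protected arm
Product: 25 cis-fused hexahydronaphthalene methyl ester with CH2OH on the arm cyclohexane
Conditions: Bu4NF, THF, 0 °C → rt
Reagents that add atoms: none
Why: fluoride-induced cleavage of the Si–O bond frees the primary alcohol and does not touch the hindered angular ester.

Step 17
Reactants: 25 cis-fused hexahydronaphthalene methyl ester with CH2OH on the arm
Product: 26 arm carboxylic acid with the angular methyl ester still in place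
Conditions: 2,2,6,6-tetramethylpiperidin-1-oxyl (TEMPO, 20 mol%), PhI(OAc)2 (2.5 equiv), MeCN–H2O, rt
Reagents that add atoms: water, O
Why: oxoammonium oxidation of the primary alcohol to the aldehyde and of its hydrate to the acid should spare the four alkenes, and the mildly acidic medium should not epimerise the trans cyclohexane.

Step 18
Reactants: 26 arm carboxylic acid with the angular methyl ester
Product: 27 CNP0151628.5
Conditions: n-PrSLi (6 equiv), HMPA, rt; then aq. HCl
Reagents that add atoms: none
Why: SN2 attack of thiolate on the O-methyl carbon cleaves the neopentyl-type angular ester that resists acyl substitution, and the β,γ-unsaturated acid cannot isomerise because C8a carries no hydrogen.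

**Compound list**

1 | trans-4-(methoxycarbonyl)cyclohexane-1-carboxylic acid | COC(=O)[C@H]1CC[C@@H](CC1)C(=O)O | starting material
2 | methyl trans-4-(hydroxymethyl)cyclohexane-1-carboxylate | COC(=O)[C@H]1CC[C@H](CO)CC1 | intermediate
3 | methyl trans-4-{[(tert-butyldimethylsilyl)oxy]methyl}cyclohexane-1-carboxylate | COC(=O)[C@H]1CC[C@H](CO[Si](C)(C)C(C)(C)C)CC1 | intermediate
4 | trans-4-{[(tert-butyldimethylsilyl)oxy]methyl}cyclohexane-1-carbaldehyde | O=C[C@H]1CC[C@H](CO[Si](C)(C)C(C)(C)C)CC1 | intermediate
5 | tert-butyl[(trans-4-ethynylcyclohexyl)methoxy]dimethylsilane | C#C[C@H]1CC[C@H](CO[Si](C)(C)C(C)(C)C)CC1 | intermediate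
6 | dimethyl[(E)-2-(trans-4-{[(tert-butyldimethylsilyl)oxy]methyl}cyclohexyl)prop-1-en-1-yl]alane | C/C(=C\[Al](C)C)[C@H]1CC[C@H](CO[Si](C)(C)C(C)(C)C)CC1 | intermediate (not isolated)
7 | tert-butyl({trans-4-[(E)-1-iodoprop-1-en-2-yl]cyclohexyl}methoxy)dimethylsilane | C/C(=C\I)[C@H]1CC[C@H](CO[Si](C)(C)C(C)(C)C)CC1 | intermediate
8 | 2-methylbut-1-en-3-yne | CC(=C)C#C | starting material
9 | (E)-4,4,5,5-tetramethyl-2-(3-methylbuta-1,3-dien-1-yl)-1,3,2-dioxaborolane | CC(=C)/C=C/B1OC(C)(C)C(C)(C)O1 | intermediate
10 | tert-butyldimethyl({trans-4-[(2E,4E)-6-methylhepta-2,4,6-trien-2-yl]cyclohexyl}methoxy)silane | CC(=C)/C=C/C=C(\C)[C@H]1CC[C@H](CO[Si](C)(C)C(C)(C)C)CC1 | intermediate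
11 | (5R)-5-{[(1R,2S,5R)-2-isopropyl-5-methylcyclohexyl]oxy}furan-2(5H)-one | O=C1O[C@@H](O[C@@H]2C[C@H](C)CC[C@H]2C(C)C)C=C1 | starting material
12 | endo Diels–Alder adduct, cis-fused menthyloxy lactone on ring B (arm on C1, C=O on C8a and acetal carbon on C4a all cis; menthyloxy anti to ring B) | O=C1O[C@@H](O[C@@H]2C[C@H](C)CC[C@H]2C(C)C)[C@@H]3CC(C)=C[C@H](/C=C(\C)[C@H]4CC[C@H](CO[Si](C)(C)C(C)(C)C)CC4)[C@H]13 | intermediate
13 | potassium salt of the ring B acid with CHO (C5) on C4a | [K+].[O-]C(=O)[C@@H]1[C@H](C=O)CC(C)=C[C@@H]1/C=C(\C)[C@H]2CC[C@H](CO[Si](C)(C)C(C)(C)C)CC2 | intermediate (not isolated)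
14 | potassium salt of the ring B acid with CH2OH (C5) on C4a | [K+].[O-]C(=O)[C@@H]1[C@H](CO)CC(C)=C[C@@H]1/C=C(\C)[C@H]2CC[C@H](CO[Si](C)(C)C(C)(C)C)CC2 | intermediate (not isolated)
15 | methyl ester of ring B with CH2OH (C5) on C4a, all-cis | COC(=O)[C@@H]1[C@H](CO)CC(C)=C[C@@H]1/C=C(\C)[C@H]2CC[C@H](CO[Si](C)(C)C(C)(C)C)CC2 | intermediate
16 | methyl ester of ring B with CH2I (C5) on C4a, all-cis | COC(=O)[C@@H]1[C@H](CI)CC(C)=C[C@@H]1/C=C(\C)[C@H]2CC[C@H](CO[Si](C)(C)C(C)(C)C)CC2 | intermediate
17 | (S)-citronellal | CC(C)=CCC[C@H](C)CC=O | starting material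
18 | (E)-SAMP hydrazone of (S)-citronellal | CC(C)=CCC[C@H](C)C/C=N/N1CCC[C@H]1COC | intermediate
19 | lithium azaenolate of 18 | CC(C)=CCC[C@H](C)/C=C/N([Li])N1CCC[C@H]1COC | intermediate (not isolated)
20 | SAMP hydrazone alkylated at C6 with the ring B iodide | CC(C)=CCC[C@H](C)[C@H](/C=N/N1CCC[C@H]1COC)C[C@@H]2CC(C)=C[C@H](/C=C(\C)[C@H]3CC[C@H](CO[Si](C)(C)C(C)(C)C)CC3)[C@@H]2C(=O)OC | intermediate
21 | C7 aldehyde | CC(C)=CCC[C@H](C)[C@H](C=O)C[C@@H]1CC(C)=C[C@H](/C=C(\C)[C@H]2CC[C@H](CO[Si](C)(C)C(C)(C)C)CC2)[C@@H]1C(=O)OC | intermediate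
22 | ring B methyl ester with enolisable C8a–H and the (Z)-bromovinyl chain on C4a (key-step precursor) | CC(C)=CCC[C@H](C)[C@H](/C=C\Br)C[C@@H]1CC(C)=C[C@H](/C=C(\C)[C@H]2CC[C@H](CO[Si](C)(C)C(C)(C)C)CC2)[C@@H]1C(=O)OC | intermediate
23 | potassium ester enolate of 22 | CC(C)=CCC[C@H](C)[C@H](/C=C\Br)C[C@@H]1CC(C)=C[C@H](/C=C(\C)[C@H]2CC[C@H](CO[Si](C)(C)C(C)(C)C)CC2)C1=C([O-])OC.[K+] | intermediate (not isolated)
24 | cis-fused hexahydronaphthalene methyl ester with silyl-protected arm (key-step product) | CC(C)=CCC[C@H](C)[C@@H]1C=C[C@]2(C(=O)OC)[C@@H](CC(C)=C[C@@H]2/C=C(\C)[C@H]2CC[C@H](CO[Si](C)(C)C(C)(C)C)CC2)C1 | intermediate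
25 | cis-fused hexahydronaphthalene methyl ester with CH2OH on the arm | CC(C)=CCC[C@H](C)[C@@H]1C=C[C@]2(C(=O)OC)[C@@H](CC(C)=C[C@@H]2/C=C(\C)[C@H]2CC[C@H](CO)CC2)C1 | intermediate
26 | arm carboxylic acid, angular methyl ester | CC(C)=CCC[C@H](C)[C@@H]1C=C[C@]2(C(=O)OC)[C@@H](CC(C)=C[C@@H]2/C=C(\C)[C@H]2CC[C@H](C(=O)O)CC2)C1 | intermediate
27 | CNP0151628.5 | CC(C)=CCC[C@H](C)[C@@H]1C=C[C@]2(C(=O)O)[C@@H](CC(C)=C[C@@H]2/C=C(\C)[C@H]2CC[C@H](C(=O)O)CC2)C1 | target

**Step count and risk**

Total: 18 steps. Longest linear sequence: 16 steps (1–5, 7–10, 12–18).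

Steps most likely to fail:

1. Step 15 (key step). What may go wrong: β-hydride loss from the carbon-bound palladium enolate (C1–H or C4a–H) that hands the hydrogen to C8 and leaves a debrominated vinyl group; loss of HBr from the (Z)-bromoalkene to the alkyne if any base outlives enolisation; closure on the other face of C8a to the trans-fused isomer. Fallback: form C8a–C8 by an intramolecular Reformatsky aldol and make the alkene by dehydration. It sets out from 21. A Wittig reaction with Ph3P=CHOMe (from (methoxymethyl)triphenylphosphonium chloride and KN(SiMe3)2, THF, −78 → 0 °C) gives the one-carbon-longer methyl enol ether F1. LiN(i-Pr)2 then CBr4 at −78 °C gives the C8a bromo ester F2. Hg(OAc)2 in THF–H2O followed by KI frees the bromo aldehyde F3, whose aldehyde carbon is C8. SmI2 in THF at −78 °C makes the samarium enolate at C8a, which adds to the aldehyde and closes ring A as the C8 carbinol F4. Burgess reagent (methyl N-(triethylammoniumsulfonyl)carbamate, toluene, 70 °C) dehydrates it; elimination can only go toward C7 because C8a bears no hydrogen, and the route is rejoined at 24.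

2. Step 12. What may go wrong: proton transfer from C8a–H of 16 to the azaenolate, after which the ester enolate closes onto C5 to a cyclopropane; slow SN2 between two β-branched partners, so that the mixture must be warmed and the ester carbonyl is attacked. Fallback: carry C8a as a dithiane through the coupling, so that no enolisable or electrophilic carbonyl is present. It sets out from 15. i-Bu2AlH (2.2 equiv, CH2Cl2, −78 °C) reduces the ester to the aldehyde stage, and the γ-hydroxy aldehyde closes on work-up to the lactol F5. Propane-1,3-dithiol and BF3·OEt2 (CH2Cl2, −20 °C) open it to the hydroxy dithiane F6. I2, PPh3 and imidazole give the iodide F7, used cold and at once. Alkylation of azaenolate 19 as in step 12 gives the hydrazone F8, aqueous oxalic acid the aldehyde F9, and Ph3P=CHBr the (Z)-bromoalkene F10. MeI and CaCO3 in MeCN–H2O unmask the C8a aldehyde F11; NaClO2, NaH2PO4 and 2-methylbut-2-ene oxidise it to the acid F12; TMSCHN2 in toluene–MeOH gives the methyl ester, and the route is rejoined at 22.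

3. Step 8. What may go wrong: slow cycloaddition with thermal decay or polymerisation of the triene, and erosion of the endo preference at 115 °C. Fallback: catalyst control in place of auxiliary control. It sets out from 10, which is treated with furan-2(5H)-one (O=C1OCC=C1) and the oxazaborolidinium catalyst made from 3,3-diphenyl-1-(o-tolyl)tetrahydro-1H,3H-pyrrolo[1,2-c][1,3,2]oxazaborole and HNTf2 (20 mol%, CH2Cl2, −40 → −20 °C). The antipode of the catalyst is chosen so that the endo adduct is the cis-fused lactone F13 with the ring B configuration of 15. KOH (1.05 equiv) in MeOH–H2O opens F13 to the potassium salt 14, and after evaporation MeI in DMF methylates the carboxylate; the route is rejoined at 15.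

**Further compounds**

F1 | step 15 | methyl enol ether of the one-carbon-homologated aldehyde (C6–CH=CH–OMe, E/Z mixture) | CC(C)=CCC[C@H](C)[C@H](C=COC)C[C@@H]1CC(C)=C[C@H](/C=C(\C)[C@H]2CC[C@H](CO[Si](C)(C)C(C)(C)C)CC2)[C@@H]1C(=O)OC
F2 | step 15 | C8a bromo ester of F1 (both C8a epimers) | CC(C)=CCC[C@H](C)[C@H](C=COC)C[C@@H]1CC(C)=C[C@H](/C=C(\C)[C@H]2CC[C@H](CO[Si](C)(C)C(C)(C)C)CC2)C1(Br)C(=O)OC
F3 | step 15 | C8a bromo ester with C6–CH2–CHO (aldehyde carbon = C8) | CC(C)=CCC[C@H](C)[C@H](CC=O)C[C@@H]1CC(C)=C[C@H](/C=C(\C)[C@H]2CC[C@H](CO[Si](C)(C)C(C)(C)C)CC2)C1(Br)C(=O)OC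
F4 | step 15 | cis-fused octahydronaphthalene methyl ester with OH on C8 | CC(C)=CCC[C@H](C)[C@@H]1CC(O)[C@]2(C(=O)OC)[C@@H](CC(C)=C[C@@H]2/C=C(\C)[C@H]2CC[C@H](CO[Si](C)(C)C(C)(C)C)CC2)C1
F5 | step 12 | lactol from 15 (anomeric mixture) | OC1OC[C@@H]2CC(C)=C[C@H](/C=C(\C)[C@H]3CC[C@H](CO[Si](C)(C)C(C)(C)C)CC3)[C@H]12
F6 | step 12 | ring B with 1,3-dithian-2-yl on C8a and CH2OH on C4a | OC[C@@H]1CC(C)=C[C@H](/C=C(\C)[C@H]2CC[C@H](CO[Si](C)(C)C(C)(C)C)CC2)[C@@H]1C1SCCCS1
F7 | step 12 | ring B with 1,3-dithian-2-yl on C8a and CH2I on C4a | IC[C@@H]1CC(C)=C[C@H](/C=C(\C)[C@H]2CC[C@H](CO[Si](C)(C)C(C)(C)C)CC2)[C@@H]1C1SCCCS1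
F8 | step 12 | SAMP hydrazone alkylated at C6, dithiane on C8a | CC(C)=CCC[C@H](C)[C@H](/C=N/N1CCC[C@H]1COC)C[C@@H]2CC(C)=C[C@H](/C=C(\C)[C@H]3CC[C@H](CO[Si](C)(C)C(C)(C)C)CC3)[C@@H]2C4SCCCS4
F9 | step 12 | C7 aldehyde, dithiane on C8a | CC(C)=CCC[C@H](C)[C@H](C=O)C[C@@H]1CC(C)=C[C@H](/C=C(\C)[C@H]2CC[C@H](CO[Si](C)(C)C(C)(C)C)CC2)[C@@H]1C3SCCCS3
F10 | step 12 | (Z)-bromoalkene, dithiane on C8a | CC(C)=CCC[C@H](C)[C@H](/C=C\Br)C[C@@H]1CC(C)=C[C@H](/C=C(\C)[C@H]2CC[C@H](CO[Si](C)(C)C(C)(C)C)CC2)[C@@H]1C3SCCCS3
F11 | step 12 | (Z)-bromoalkene, CHO on C8a | CC(C)=CCC[C@H](C)[C@H](/C=C\Br)C[C@@H]1CC(C)=C[C@H](/C=C(\C)[C@H]2CC[C@H](CO[Si](C)(C)C(C)(C)C)CC2)[C@@H]1C=O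
F12 | step 12 | (Z)-bromoalkene, CO2H on C8a | CC(C)=CCC[C@H](C)[C@H](/C=C\Br)C[C@@H]1CC(C)=C[C@H](/C=C(\C)[C@H]2CC[C@H](CO[Si](C)(C)C(C)(C)C)CC2)[C@@H]1C(=O)O
F13 | step 8 | cis-fused lactone of ring B (endo adduct of 10 and furan-2(5H)-one; C8a–C(=O)–O–C5H2–C4a, arm on C1 cis to both) | O=C1OC[C@@H]2CC(C)=C[C@H](/C=C(\C)[C@H]3CC[C@H](CO[Si](C)(C)C(C)(C)C)CC3)[C@H]12
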